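**Retrosynthetic overview**
1. The C5 4-hydroxybenzoate is cut back to the C5 alcohol (Steglich esterification). The alcohol comes from a vinylogous Rubottom oxidation of the C6=C7 enone, and the enone from the saturated C8 ketone.
2. The strategy rests on ring A (cyclopentane C1–C2–C3–C4–C10): its C3 hydroxyl is trans to C5 across the C3–C4 bond, and C5 is the first carbon of ring B (cycloheptenone C4–C5–C6–C7–C8–C9–C10). This is the pattern left by anti opening of a C3–C4–C5 cyclopropane at C3.
3. Key disconnection: C3–O and C5–C6 are both traced to one C3–C5 cyclopropane bond. Hydroxymercuration with inversion at C3 is followed by 7-endo addition of the C5 radical to an isopropenyl ketone on C10; ring B is formed last.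
4. The bicyclo[3.1.0]hexyl acetate precursor comes from (1R,4S,5S)-thujone by C10 alkylation anti to the cyclopropane, C1 reduction, Weinreb ketone synthesis and acetylation. The natural thujones have the mirror-image (1S,5R) bicycle, so the ketone is built de novo.
5. Ring A and the cyclopropane are formed first, together, by gold-catalysed cycloisomerisation of an enynol made by catalytic asymmetric crotylboration of 4-methylpent-2-ynal.

Key step: step 9

**Remarks**
- Core atom labels, used for all intermediates: C1 (CH–OAc), C2 (CH2), C3 (C(OH)iPr), C4 (ring-fusion CH), C5 (CH–O-aroyl), C6=C7(CH3), C8 (C=O), C9 (CH2), C10 (C–CH3). "Upper face" is the face of the C10 methyl group.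
- Assumption: metal alkoxides and borate esters that last only until aqueous work-up are treated as part of the work-up; species made in one operation and consumed in the next in the same flask are numbered.
- Assumption: the product of step 9 forms as both C7 epimers and is handled as one compound, drawn without a C7 descriptor, because step 10 makes C7 planar. It may rest partly as the C3–O–C8 hemiketal, which reacts through the open hydroxy ketone.

**Route**

Step 1
Reactants: 1 3-methylbut-1-yne
Product: 3 4-methylpent-2-ynal, via lithium acetylide 2 (not isolated)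
Conditions: n-BuLi, THF, −78 °C; DMF, −78 to 0 °C; inverse quench into cold aq. KH2PO4
Reagents that add atoms: N,N-dimethylformamide, CN(C)C=O
Why: Formylation of a lithium acetylide with DMF is a standard route to ynals, and the buffered inverse quench releases the aldehyde from the hemiaminal alkoxide without conjugate addition of dimethylamine.

Step 2
Reactants: 3 4-methylpent-2-ynal; 4 (E)-crotylboronic acid pinacol ester
Product: 5 (3S,4S)-3,7-dimethyloct-1-en-5-yn-4-ol
Conditions: (S)-3,3′-bis(2,4,6-triisopropylphenyl)-1,1′-binaphthyl-2,2′-diyl hydrogen phosphate (5 mol %), 4 Å MS, toluene, −30 °C; aq. NaHCO3 work-up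
Reagents that add atoms: 4 (E)-crotylboronic acid pinacol ester, C/C=C/CB1OC(C)(C)C(C)(C)O1
Why: Chiral phosphoric acid-catalysed crotylboration proceeds through a closed Zimmerman–Traxler chair, so the E-boronate gives the anti product and the (S)-configured acid should direct addition to the Si face of the ynal, which sets the (3S) methyl-bearing centre from which every later stereocentre is relayed (the carbinol centre is lost in step 3).

Step 3
Reactants: 5 (3S,4S)-3,7-dimethyloct-1-en-5-yn-4-ol
Product: 6 (1R,4S,5S)-4-methyl-1-(propan-2-yl)bicyclo[3.1.0]hexan-3-one (antipode of natural α-thujone)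
Conditions: (Ph3P)AuCl (2 mol %), AgSbF6 (2 mol %), CH2Cl2, 0 °C to rt
Reagents that add atoms: none
Why: Gold-catalysed cycloisomerisation of a hydroxylated 1,5-enyne: the monovalent gold cation activates the alkyne, the vinyl group attacks it to give a cyclopropyl gold carbene, and a 1,2-hydride shift from the carbinol carbon followed by loss of gold gives the ketone, with the new cyclopropane placed anti to the allylic methyl group so that the (3S) centre is translated into the (1R,5S) bicycle; the minor methyl-syn diastereomer carries the antipodal cyclopropane and is removed by chromatography here, before C10 is made planar.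

Step 4
Reactants: 6 (1R,4S,5S)-4-methyl-1-(propan-2-yl)bicyclo[3.1.0]hexan-3-one
Product: 7 trimethyl{[(1R,5R)-2-methyl-5-(propan-2-yl)bicyclo[3.1.0]hex-2-en-3-yl]oxy}silane
Conditions: TMSCl, NaI, Et3N, MeCN, rt
Reagents that add atoms: chlorotrimethylsilane, C[Si](C)(C)Cl
Why: Silyl enol ether formation under equilibrating conditions (iodotrimethylsilane generated in situ with an amine base) should give the more substituted C1=C10 enol ether, which is tetrasubstituted and conjugated with the cyclopropane, and it deliberately erases the C10 methyl stereocentre once it has done its work.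

Step 5
Reactants: 7 trimethyl{[(1R,5R)-2-methyl-5-(propan-2-yl)bicyclo[3.1.0]hex-2-en-3-yl]oxy}silane; 8 2-bromo-N-methoxy-N-methylacetamide
Product: 10 2-[(1R,2S,5R)-2-methyl-3-oxo-5-(propan-2-yl)bicyclo[3.1.0]hexan-2-yl]-N-methoxy-N-methylacetamide, via lithium enolate 9 (not isolated)
Conditions: MeLi, THF, 0 °C; then 8, DMPU, −78 to −20 °C
Reagents that add atoms: 8 2-bromo-N-methoxy-N-methylacetamide, CON(C)C(=O)CBr
Why: Methyllithium cleaves the silyl enol ether to the regiodefined lithium enolate, and SN2 alkylation by the activated alpha-bromo amide then takes place at C10 from the lower face, anti to the cyclopropane methylene C5 that sits directly over the upper face of C10, which sets the quaternary centre with the methyl syn and the acetamide arm anti to the cyclopropane.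

Step 6
Reactants: 10 2-[(1R,2S,5R)-2-methyl-3-oxo-5-(propan-2-yl)bicyclo[3.1.0]hexan-2-yl]-N-methoxy-N-methylacetamide
Product: 11 2-[(1R,2S,3S,5R)-3-hydroxy-2-methyl-5-(propan-2-yl)bicyclo[3.1.0]hexan-2-yl]-N-methoxy-N-methylacetamide
Conditions: (R)-1-methyl-3,3-diphenyltetrahydro-1H,3H-pyrrolo[1,2-c][1,3,2]oxazaborole (20 mol %), BH3·SMe2, THF, −20 °C; MeOH quench
Reagents that add atoms: none
Why: Corey–Bakshi–Shibata reduction: the (R)-oxazaborolidine distinguishes the quaternary C10 flank from the C2 methylene and delivers hydride to the lower face of C1, the face that the boat-shaped bicycle also leaves open because the endo hydrogen of the cyclopropane methylene covers the upper face, so that the (S)-carbinol with the hydroxyl cis to the C10 methyl is expected, while the Weinreb amide is reduced far more slowly than the ketone at this temperature.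

Step 7
Reactants: 11 2-[(1R,2S,3S,5R)-3-hydroxy-2-methyl-5-(propan-2-yl)bicyclo[3.1.0]hexan-2-yl]-N-methoxy-N-methylacetamide; 12 isopropenylmagnesium bromide
Product: 13 1-[(1R,2S,3S,5R)-3-hydroxy-2-methyl-5-(propan-2-yl)bicyclo[3.1.0]hexan-2-yl]-3-methylbut-3-en-2-one
Conditions: 12 (3 equiv), THF, −20 to 0 °C; inverse quench into cold aq. NH4Cl
Reagents that add atoms: 12 isopropenylmagnesium bromide, CC(=C)[Mg]Br
Why: Weinreb ketone synthesis: one equivalent of Grignard reagent deprotonates the alcohol, a second adds to the amide to give a chelated tetrahedral adduct that cannot add again and collapses to the isopropenyl ketone only on quenching, and the trans relation of the C1 alkoxide to the amide arm rules out lactonisation; no stereocentre is touched.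

Step 8
Reactants: 13 1-[(1R,2S,3S,5R)-3-hydroxy-2-methyl-5-(propan-2-yl)bicyclo[3.1.0]hexan-2-yl]-3-methylbut-3-en-2-one
Product: 14 (1R,3S,4S,5R)-4-methyl-4-(3-methyl-2-oxobut-3-en-1-yl)-1-(propan-2-yl)bicyclo[3.1.0]hexan-3-yl acetate
Conditions: Ac2O, 4-(dimethylamino)pyridine (cat.), pyridine, rt
Reagents that add atoms: acetic anhydride, CC(=O)OC(C)=O
Why: DMAP-catalysed acylation of the hindered secondary alcohol with acetic anhydride gives the acetate without touching a stereocentre or the base-sensitive isopropenyl ketone.

Step 9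
Reactants: 14 (1R,3S,4S,5R)-4-methyl-4-(3-methyl-2-oxobut-3-en-1-yl)-1-(propan-2-yl)bicyclo[3.1.0]hexan-3-yl acetate
Product: 16 (1S,3R,3aS,8aS)-3-hydroxy-6,8a-dimethyl-7-oxo-3-(propan-2-yl)decahydroazulen-1-yl acetate (both C7 epimers; azulene locant 6), via alkylmercury trifluoroacetate 15 (not isolated)
Conditions: Hg(O2CCF3)2 (1.05 equiv), THF/H2O 3:1, 0 °C; then CH2Cl2 (to 5 mM), aq. NaBH4 by syringe pump, 0 °C
Reagents that add atoms: water, O
Why: Proposed new method: divalent mercury attacks the cyclopropane at its unhindered methylene C5 while the bond from C5 to the quaternary C3, the carbon that best carries positive charge, breaks and water enters C3 from the lower face, anti to the departing C5 (assistance by the C8 carbonyl from the same face would lead after hydrolysis to the same carbinol), so C3 is inverted and its hydroxyl ends trans to C5 across C3–C4; borohydride then converts the C5–Hg bond into an alkylmercury hydride whose radical chain releases a primary C5 radical. This nucleophilic radical adds to the unsubstituted terminus C6 of the isopropenyl ketone in a 7-endo-trig closure of ring B, and the tertiary alpha-keto radical at C7 is quenched by hydrogen transfer from the mercury hydride. The closest known reactions are the solvomercuration of cyclopropanes, which cleaves the bond between the least and the most substituted carbon with inversion at the nucleophile terminus, and the reductive mercury (Giese) method for radical conjugate addition, which has not been used for a 7-endo closure coupled to a cyclopropane opening. Of the stereocentres formed, C3 is fixed by the stereospecific anti opening, the trans ring fusion is inherited unchanged from C4 and C10, and C7 forms without control and is removed in step 10. The step needs mercury to attack the electron-rich strained sigma bond and not the electron-poor enone, which the donor-substituted cyclopropane and one equivalent of Hg(O2CCF3)2 at 0 °C should secure, and it needs ring closure to outrun hydrogen capture and 6-exo attack, which the polarity match at C6, the substituted and mismatched C7, and slow addition of hydride at 5 mM should secure.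

Step 10
Reactants: 16 (1S,3R,3aS,8aS)-3-hydroxy-6,8a-dimethyl-7-oxo-3-(propan-2-yl)decahydroazulen-1-yl acetate
Product: 17 (1S,3R,3aS,8aS)-3-hydroxy-6,8a-dimethyl-7-oxo-3-(propan-2-yl)-1,2,3,3a,4,7,8,8a-octahydroazulen-1-yl acetate
Conditions: 2-iodoxybenzoic acid (IBX, 2 equiv), 4-methoxypyridine N-oxide (2 equiv), DMSO, rt to 40 °C
Reagents that add atoms: none
Why: IBX dehydrogenation of a ketone through its enol can only introduce unsaturation on the C7 side because C10 is quaternary, so both C7 epimers should converge on the endocyclic trisubstituted C6=C7 enone, and the tertiary alcohol and the acetate are inert to the reagent.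

Step 11
Reactants: 17 (1S,3R,3aS,8aS)-3-hydroxy-6,8a-dimethyl-7-oxo-3-(propan-2-yl)-1,2,3,3a,4,7,8,8a-octahydroazulen-1-yl acetate
Product: 18 (1S,3R,3aS,8aS)-3-hydroxy-6,8a-dimethyl-3-(propan-2-yl)-7-{[tri(propan-2-yl)silyl]oxy}-1,2,3,3a,8,8a-hexahydroazulen-1-yl acetate
Conditions: TIPSOTf (1.3 equiv), Et3N (3 equiv), CH2Cl2, −78 °C to rt
Reagents that add atoms: triisopropylsilyl trifluoromethanesulfonate, CC(C)[Si](C(C)C)(C(C)C)OS(=O)(=O)C(F)(F)F
Why: Soft enolisation with a silyl triflate and an amine: O-silylation of the enone followed by loss of a gamma proton from C5 should give the linearly conjugated dienol ether, favoured because the alpha' protons on C9 are neopentylic and shielded by the silyl group that the C7 methyl pushes toward C9 and because the 1-siloxydiene is the more stabilised isomer, while the bulky silyl triflate leaves the tertiary C3 hydroxyl free.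

Step 12
Reactants: 18 (1S,3R,3aS,8aS)-3-hydroxy-6,8a-dimethyl-3-(propan-2-yl)-7-{[tri(propan-2-yl)silyl]oxy}-1,2,3,3a,8,8a-hexahydroazulen-1-yl acetate
Product: 20 (1S,3R,3aR,4R,8aS)-3,4-dihydroxy-6,8a-dimethyl-7-oxo-3-(propan-2-yl)-1,2,3,3a,4,7,8,8a-octahydroazulen-1-yl acetate, via siloxy epoxide 19 (not isolated)
Conditions: 3-chloroperbenzoic acid (mCPBA, 1.1 equiv), CH2Cl2, −40 to 0 °C; aq. NaHCO3/Na2S2O3 work-up
Reagents that add atoms: 3-chloroperbenzoic acid, OOC(=O)c1cccc(Cl)c1
Why: Vinylogous Rubottom oxidation: the peracid epoxidises the terminal C5=C6 bond of the siloxydiene (the C7=C8 bond is screened by the triisopropylsiloxy group and by C10) from the lower face, which is the face anti to the C10 methyl and the C3 isopropyl group and the one on which the free C3 hydroxyl can hydrogen-bond to the peracid, and opening of the epoxide by the enol ether leaves the oxygen on C5 and restores the enone, so that the C5 hydroxyl is set cis to the C3 hydroxyl.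

Step 13
Reactants: 21 4-hydroxybenzoic acid
Product: 23 4-{[tert-butyl(dimethyl)silyl]oxy}benzoic acid, via bis-silyl ester 22 (not isolated)
Conditions: TBSCl (2.3 equiv), imidazole, DMF, rt; then AcOH/THF/H2O, rt
Reagents that add atoms: tert-butyl(chloro)dimethylsilane, CC(C)(C)[Si](C)(C)Cl
Why: Both acidic hydroxyl groups are silylated with the silyl chloride and imidazole, and the much more labile silyl ester is then hydrolysed selectively in aqueous acetic acid, which leaves the aryl silyl ether in place.

Step 14
Reactants: 20 (1S,3R,3aR,4R,8aS)-3,4-dihydroxy-6,8a-dimethyl-7-oxo-3-(propan-2-yl)-1,2,3,3a,4,7,8,8a-octahydroazulen-1-yl acetate; 23 4-{[tert-butyl(dimethyl)silyl]oxy}benzoic acid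
Product: 24 (1S,3R,3aR,4R,8aS)-1-(acetyloxy)-3-hydroxy-6,8a-dimethyl-7-oxo-3-(propan-2-yl)-1,2,3,3a,4,7,8,8a-octahydroazulen-4-yl 4-{[tert-butyl(dimethyl)silyl]oxy}benzoate
Conditions: N,N′-dicyclohexylcarbodiimide (DCC), 4-(dimethylamino)pyridine, CH2Cl2, 0 °C to rt
Reagents that add atoms: 23 4-{[tert-butyl(dimethyl)silyl]oxy}benzoic acid, CC(C)(C)[Si](C)(C)Oc1ccc(cc1)C(O)=O
Why: Steglich esterification acylates the secondary allylic C5 hydroxyl in preference to the hindered tertiary C3 hydroxyl, and since the C5–O bond is not broken the configuration set in step 12 is retained.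

Step 15
Reactants: 24 (1S,3R,3aR,4R,8aS)-1-(acetyloxy)-3-hydroxy-6,8a-dimethyl-7-oxo-3-(propan-2-yl)-1,2,3,3a,4,7,8,8a-octahydroazulen-4-yl 4-{[tert-butyl(dimethyl)silyl]oxy}benzoate
Product: 25 (1S,3R,3aR,4R,8aS)-1-(acetyloxy)-3-hydroxy-6,8a-dimethyl-7-oxo-3-(propan-2-yl)-1,2,3,3a,4,7,8,8a-octahydroazulen-4-yl 4-hydroxybenzoate (CNP0087181.1)
Conditions: HF·pyridine, pyridine/THF, 0 °C
Reagents that add atoms: none
Why: Fluoride cleaves the aryl silyl ether under buffered, mildly acidic conditions that spare the acetate, the allylic aroyl ester, the enone and the tertiary alcohol, which gives the target without touching a stereocentre.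

**Compound list**
1 | 3-methylbut-1-yne | CC(C)C#C | starting material
2 | lithium 3-methylbut-1-yn-1-ide (lithium acetylide) | CC(C)C#C[Li] | intermediate (not isolated)
3 | 4-methylpent-2-ynal | CC(C)C#CC=O | intermediate
4 | (E)-crotylboronic acid pinacol ester | C/C=C/CB1OC(C)(C)C(C)(C)O1 | starting material
5 | (3S,4S)-3,7-dimethyloct-1-en-5-yn-4-ol | C=C[C@H](C)[C@H](O)C#CC(C)C | intermediate
6 | (1R,4S,5S)-4-methyl-1-(propan-2-yl)bicyclo[3.1.0]hexan-3-one | O=C1C[C@@]2(C(C)C)C[C@H]2[C@@H]1C | intermediate
7 | trimethyl{[(1R,5R)-2-methyl-5-(propan-2-yl)bicyclo[3.1.0]hex-2-en-3-yl]oxy}silane | C[Si](C)(C)OC1=C(C)[C@@H]2C[C@]2(C(C)C)C1 | intermediate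
8 | 2-bromo-N-methoxy-N-methylacetamide | CON(C)C(=O)CBr | starting material
9 | lithium (1R,5R)-2-methyl-5-(propan-2-yl)bicyclo[3.1.0]hex-2-en-3-olate (lithium enolate) | [Li]OC1=C(C)[C@@H]2C[C@]2(C(C)C)C1 | intermediate (not isolated)
10 | 2-[(1R,2S,5R)-2-methyl-3-oxo-5-(propan-2-yl)bicyclo[3.1.0]hexan-2-yl]-N-methoxy-N-methylacetamide | O=C1C[C@@]2(C(C)C)C[C@H]2[C@]1(C)CC(=O)N(C)OC | intermediate
11 | 2-[(1R,2S,3S,5R)-3-hydroxy-2-methyl-5-(propan-2-yl)bicyclo[3.1.0]hexan-2-yl]-N-methoxy-N-methylacetamide | O[C@H]1C[C@@]2(C(C)C)C[C@H]2[C@]1(C)CC(=O)N(C)OC | intermediate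
12 | isopropenylmagnesium bromide | CC(=C)[Mg]Br | starting material
13 | 1-[(1R,2S,3S,5R)-3-hydroxy-2-methyl-5-(propan-2-yl)bicyclo[3.1.0]hexan-2-yl]-3-methylbut-3-en-2-one | O[C@H]1C[C@@]2(C(C)C)C[C@H]2[C@]1(C)CC(=O)C(C)=C | intermediate
14 | (1R,3S,4S,5R)-4-methyl-4-(3-methyl-2-oxobut-3-en-1-yl)-1-(propan-2-yl)bicyclo[3.1.0]hexan-3-yl acetate (key-step precursor) | CC(=O)O[C@H]1C[C@@]2(C(C)C)C[C@H]2[C@]1(C)CC(=O)C(C)=C | intermediate
15 | (1S,2S,3S,4R)-4-hydroxy-2-methyl-2-(3-methyl-2-oxobut-3-en-1-yl)-4-(propan-2-yl)-3-{[(trifluoroacetoxy)mercurio]methyl}cyclopentyl acetate (alkylmercury trifluoroacetate) | CC(=O)O[C@H]1C[C@@](O)(C(C)C)[C@@H](C[Hg]OC(=O)C(F)(F)F)[C@]1(C)CC(=O)C(C)=C | intermediate (not isolated)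
16 | (1S,3R,3aS,8aS)-3-hydroxy-6,8a-dimethyl-7-oxo-3-(propan-2-yl)decahydroazulen-1-yl acetate, both C7 epimers (key-step product) | CC(=O)O[C@H]1C[C@@](O)(C(C)C)[C@H]2CCC(C)C(=O)C[C@]12C | intermediate
17 | (1S,3R,3aS,8aS)-3-hydroxy-6,8a-dimethyl-7-oxo-3-(propan-2-yl)-1,2,3,3a,4,7,8,8a-octahydroazulen-1-yl acetate | CC(=O)O[C@H]1C[C@@](O)(C(C)C)[C@H]2CC=C(C)C(=O)C[C@]12C | intermediate
18 | (1S,3R,3aS,8aS)-3-hydroxy-6,8a-dimethyl-3-(propan-2-yl)-7-{[tri(propan-2-yl)silyl]oxy}-1,2,3,3a,8,8a-hexahydroazulen-1-yl acetate | CC(=O)O[C@H]1C[C@@](O)(C(C)C)[C@H]2C=CC(C)=C(O[Si](C(C)C)(C(C)C)C(C)C)C[C@]12C | intermediate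
19 | C5–C6 epoxide of 18 (azulene locants 4,5), oxygen on the lower face, C7=C8 silyl enol ether intact (siloxy epoxide) | CC(=O)O[C@H]1C[C@@](O)(C(C)C)[C@H]2[C@@H]3O[C@@H]3C(C)=C(O[Si](C(C)C)(C(C)C)C(C)C)C[C@]12C | intermediate (not isolated)
20 | (1S,3R,3aR,4R,8aS)-3,4-dihydroxy-6,8a-dimethyl-7-oxo-3-(propan-2-yl)-1,2,3,3a,4,7,8,8a-octahydroazulen-1-yl acetate | CC(=O)O[C@H]1C[C@@](O)(C(C)C)[C@H]2[C@H](O)C=C(C)C(=O)C[C@]12C | intermediate
21 | 4-hydroxybenzoic acid | OC(=O)c1ccc(O)cc1 | starting material
22 | tert-butyl(dimethyl)silyl 4-{[tert-butyl(dimethyl)silyl]oxy}benzoate (bis-silyl ester) | CC(C)(C)[Si](C)(C)OC(=O)c1ccc(O[Si](C)(C)C(C)(C)C)cc1 | intermediate (not isolated)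
23 | 4-{[tert-butyl(dimethyl)silyl]oxy}benzoic acid | CC(C)(C)[Si](C)(C)Oc1ccc(cc1)C(O)=O | intermediate
24 | (1S,3R,3aR,4R,8aS)-1-(acetyloxy)-3-hydroxy-6,8a-dimethyl-7-oxo-3-(propan-2-yl)-1,2,3,3a,4,7,8,8a-octahydroazulen-4-yl 4-{[tert-butyl(dimethyl)silyl]oxy}benzoate | CC(=O)O[C@H]1C[C@@](O)(C(C)C)[C@H]2[C@H](OC(=O)c3ccc(O[Si](C)(C)C(C)(C)C)cc3)C=C(C)C(=O)C[C@]12C | intermediate
25 | (1S,3R,3aR,4R,8aS)-1-(acetyloxy)-3-hydroxy-6,8a-dimethyl-7-oxo-3-(propan-2-yl)-1,2,3,3a,4,7,8,8a-octahydroazulen-4-yl 4-hydroxybenzoate | CC(=O)O[C@H]1C[C@@](O)(C(C)C)[C@H]2[C@H](OC(=O)c3ccc(O)cc3)C=C(C)C(=O)C[C@]12C | target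

**Step count**
Total: 15 steps. Longest linear sequence: 14 steps (steps 1–12, 14, 15); step 13 is a one-step side branch.

**Steps most likely to fail**

Step 9 (bears the label). The C5 radical may be reduced by the alkylmercury hydride before it reaches C6, so that the ring stays open. The fallback uses known chemistry and sets out from 14. The hydroxymercuration is run as in step 9 to give 15, which is treated with I2 in place of hydride (iododemercuration) to give the primary iodide (1S,2S,3S,4R)-4-hydroxy-3-(iodomethyl)-2-methyl-2-(3-methyl-2-oxobut-3-en-1-yl)-4-(propan-2-yl)cyclopentyl acetate F1. Slow addition of Bu3SnH with azobisisobutyronitrile in benzene at 80 °C and 5 mM then generates the same C5 radical at a much lower stationary concentration of hydrogen donor. The tin hydride 7-endo-trig cyclisation onto the enone comes back to the route at 16.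

Step 11. Deprotonation may occur at the alpha' methylene C9 instead of C5, which would give the cross-conjugated dienol ether and lead to oxidation at the wrong carbon. The fallback avoids enolisation and sets out from 17. Wohl–Ziegler bromination (N-bromosuccinimide, azobisisobutyronitrile, PhCF3, 80 °C) at the only allylic methylene, C5, should give the gamma-bromo enone F2, the C5 bromide of 17. Silver-assisted solvolysis (AgOTf, aqueous acetone) then lets water attack the allyl cation at C5 from the lower face. This comes back to the route at 20 and bypasses 18 and 19.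

Step 12. The peracid may attack the enol ether bond C7=C8 (alpha-hydroxylation) or deliver oxygen to the upper face of C5=C6. The fallback sets out from 18. Kinetic protodesilylation (Bu4NF, AcOH, THF, −78 °C) protonates the dienolate at C7 and should give the beta,gamma-unsaturated ketone F3, with C5=C6 as the only alkene. That isolated alkene is epoxidised under direction of the homoallylic C3 hydroxyl (VO(acac)2, tert-butyl hydroperoxide, CH2Cl2) to give the lower-face epoxy ketone F4. DBU then opens the beta,gamma-epoxy ketone by E1cB elimination, and the route is rejoined at 20.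

**Further compounds**
F1 | step 9 | (1S,2S,3S,4R)-4-hydroxy-3-(iodomethyl)-2-methyl-2-(3-methyl-2-oxobut-3-en-1-yl)-4-(propan-2-yl)cyclopentyl acetate | CC(=O)O[C@H]1C[C@@](O)(C(C)C)[C@@H](CI)[C@]1(C)CC(=O)C(C)=C
F2 | step 11 | C5 bromide of 17 (gamma-bromo enone, bromine configuration not controlled) | CC(=O)O[C@H]1C[C@@](O)(C(C)C)[C@H]2C(Br)C=C(C)C(=O)C[C@]12C
F3 | step 12 | beta,gamma-unsaturated ketone isomer of 17 (C5=C6 alkene, C7 epimers) | CC(=O)O[C@H]1C[C@@](O)(C(C)C)[C@H]2C=CC(C)C(=O)C[C@]12C
F4 | step 12 | C5–C6 lower-face epoxide of F3 (beta,gamma-epoxy ketone, C7 epimers) | CC(=O)O[C@H]1C[C@@](O)(C(C)C)[C@H]2[C@@H]3O[C@@H]3C(C)C(=O)C[C@]12C
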